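**Assumption (one line):** Kuwanon A as drawn has no stereocentre (the gem-dimethyl carbon carries two identical methyls), so "single enantiomer" is trivially met. The route needs no stereocontrol, and the two transient racemic CH centres (in 9 and 11) are destroyed before the end.

## Retrosynthetic overview
1. Kuwanon A comes from the 4'-O-MOM flavone (12). The pyranone ring (O1–C2 bond) is closed last by acid cyclodehydration of a 1,3-diketone (11).
2. **Key bold step:** the diketone is made in one operation by thermal C-acylation of unprotected phloroglucinol with an acylketene. The acylketene is generated from an α-prenyl tert-butyl aroylacetate (9). This builds the A-ring and C3–prenyl-bearing skeleton together and leaves the 5,7-OH groups free, so they need no protecting groups.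
3. The aroylacetate comes from a Claisen condensation of a chromene ester (5). The 2,2-dimethylchromene is formed regiospecifically by phenol/prenal [3+3] annulation on methyl 4-O-MOM-resorcylate, where C3 is the only ortho position free for ring closure.
4. Order of ring formation: B-ring chromene, then C-ring pyranone. The A-ring comes from phloroglucinol.

## Forward route

**Step 1**
Reactants: 1 (methyl 2,4-dihydroxybenzoate), 2 (chloromethyl methyl ether, MOMCl)
Product: 3 (methyl 2-hydroxy-4-(methoxymethoxy)benzoate)
Conditions: MOMCl, i-Pr2NEt, CH2Cl2, 0 °C → rt
Reagents that add atoms: MOMCl, COCCl (adds CH2OCH3)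
Why: The 2-OH is locked in a hydrogen bond to the ester C=O, while the 4-OH is more acidic and exposed, so regioselective O-alkylation (MOM protection) occurs at O4. This leaves C3 as the only ortho position of the 2-OH that can form a ring. No stereocentre is formed.

**Step 2**
Reactants: 3, 4 (prenal, 3-methylbut-2-enal)
Product: 5 (methyl 5-(methoxymethoxy)-2,2-dimethyl-2H-chromene-8-carboxylate)
Conditions: prenal (3 equiv), EDDA (ethylenediammonium diacetate, 10 mol%), xylene, 140 °C, sealed tube
Reagents that add atoms: prenal, CC(C)=CC=O (adds C5H8 as the pyran ring; its O leaves as water)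
Why: Phenol–enal [3+3] annulation: Knoevenagel-type C-alkylation at C3, then 6π-oxa-electrocyclisation of the ortho-quinone methide, gives the 2,2-dimethyl-2H-chromene. Ring closure is only possible onto C3, so the angular regiochemistry is unambiguous. No stereocentre is formed.

**Step 3**
Reactants: 5, 6 (tert-butyl acetate)
Product: 7 (tert-butyl 3-(5-MOMO-2,2-dimethyl-2H-chromen-8-yl)-3-oxopropanoate)
Conditions: LiCH2CO2tBu (from tBuOAc, LDA, 3 equiv), THF, −78 °C → rt; NH4Cl work-up
Reagents that add atoms: tert-butyl acetate, CC(=O)OC(C)(C)C (adds CH2CO2tBu; MeOH leaves)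
Why: Crossed Claisen condensation of a non-enolisable aryl ester with an ester enolate; deprotonation of the product β-ketoester drives the reaction. No stereocentre is formed.

**Step 4**
Reactants: 7, 8 (prenyl bromide)
Product: 9 (tert-butyl 2-aroyl-5-methylhex-4-enoate, i.e. the α-prenyl β-ketoester, racemic)
Conditions: prenyl bromide (1.2 equiv), K2CO3, acetone, 50 °C
Reagents that add atoms: prenyl bromide, CC(C)=CCBr (adds C5H9)
Why: The stabilised enolate of the β-ketoester undergoes SN2 C-alkylation at the primary allylic carbon, installing the future C3 prenyl group. This creates a racemic α-CH centre that is removed in Step 5 when the planar acylketene forms.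

**Step 5**
Reactants: 9, 10 (phloroglucinol)
Product: 11 (2-hydroxyaryl 1,3-diketone, racemic: 1-(2,4,6-trihydroxyphenyl)-2-prenyl-3-(chromenyl)propane-1,3-dione)
Conditions: phloroglucinol (3 equiv, dried by azeotrope), xylene, 140 °C, sealed tube, 16 h
Reagents that add atoms: phloroglucinol, Oc1cc(O)cc(O)c1 (becomes the A-ring)
Why: **Proposed new method:** At 140 °C the tert-butyl β-ketoester loses tBuOH to give a transient α-prenyl aroylketene. The very C-nucleophilic phloroglucinol traps it irreversibly at carbon, whereas any O-acyl adducts re-form the ketene and so funnel to the C-acyl product. The result is the Baker–Venkataraman-type diketone without a B–V rearrangement or A-ring protecting groups. Closest known chemistry: acylketene generation from tert-butyl acetoacetate or dioxinones and nucleophile trapping, combined with Friedel–Crafts/Houben–Hoesch-type C-acylation of phloroglucinol. The α-CH stereocentre of 11 is epimerisable and is destroyed in Step 6.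

**Step 6**
Reactants: 11
Product: 12 (5,7-dihydroxy-3-prenyl-4'-O-MOM-2',3'-chromeno-flavone)
Conditions: TsOH·H2O (0.2 equiv), 4 Å MS, toluene, 80 °C, 2 h
Reagents that add atoms: none (loses H2O)
Why: Acid-catalysed cyclodehydration of the o-hydroxyaryl 1,3-diketone (the usual flavone-forming step) closes the pyranone; the new C2=C3 bond is sp2, so no stereocentre remains. Any partial MOM loss here is harmless because Step 7 removes it anyway.

**Step 7**
Reactants: 12
Product: 13 (Kuwanon A)
Conditions: ZnBr2 (3 equiv), n-PrSH (6 equiv), CH2Cl2, rt, 1 h
Reagents that add atoms: none (the MOM group leaves as n-PrSCH2OMe)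
Why: Lewis-acid/thiol cleavage of the aryl MOM acetal is mild and leaves the chromene, prenyl alkene and chelated 5-OH untouched. No hydrogenolysis is used, so both alkenes survive.

## Compound list
1 | methyl 2,4-dihydroxybenzoate | COC(=O)c1ccc(O)cc1O | starting material
2 | chloromethyl methyl ether (MOMCl) | COCCl | starting material
3 | methyl 2-hydroxy-4-(methoxymethoxy)benzoate | COC(=O)c1ccc(OCOC)cc1O | intermediate
4 | prenal (3-methylbut-2-enal) | CC(C)=CC=O | starting material
5 | methyl 5-(methoxymethoxy)-2,2-dimethyl-2H-chromene-8-carboxylate | COC(=O)c1ccc(OCOC)c2c1OC(C)(C)C=C2 | intermediate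
6 | tert-butyl acetate | CC(=O)OC(C)(C)C | starting material
7 | tert-butyl 3-(5-MOMO-2,2-dimethyl-2H-chromen-8-yl)-3-oxopropanoate | CC(C)(C)OC(=O)CC(=O)c1ccc(OCOC)c2c1OC(C)(C)C=C2 | intermediate
8 | prenyl bromide | CC(C)=CCBr | starting material
9 | tert-butyl 2-aroyl-5-methylhex-4-enoate (α-prenyl β-ketoester, racemic) | CC(C)(C)OC(=O)C(CC=C(C)C)C(=O)c1ccc(OCOC)c2c1OC(C)(C)C=C2 | intermediate
10 | phloroglucinol | Oc1cc(O)cc(O)c1 | starting material
11 | 1,3-diketone (racemic) | CC(C)=CCC(C(=O)c1c(O)cc(O)cc1O)C(=O)c1ccc(OCOC)c2c1OC(C)(C)C=C2 | intermediate
12 | 4'-O-MOM Kuwanon A | CC(C)=CCc1c(-c2ccc(OCOC)c3c2OC(C)(C)C=C3)oc2cc(O)cc(O)c2c1=O | intermediate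
13 | Kuwanon A (achiral) | CC(C)=CCc1c(-c2ccc(O)c3c2OC(C)(C)C=C3)oc2cc(O)cc(O)c2c1=O | target

## Totals
- Total steps: 7.
- Longest linear sequence: 7 steps (1 → 3 → 5 → 7 → 9 → 11 → 12 → 13). Phloroglucinol enters convergently at Step 5.

## Three steps most likely to fail
1. **Step 5 (acylketene C-acylation of phloroglucinol).** The acylketene is hindered and could dimerise, or O-acylation could win over C-acylation. *Fallback (different approach):* take the classical Baker–Venkataraman route from the same B-ring fragment. Hydrolyse 5 and make the aroyl chloride, esterify 2-hydroxy-4,6-bis(MOMO)acetophenone, do the KOtBu B–V rearrangement, C-prenylate the diketone with prenyl bromide/K2CO3, then cyclise and deprotect.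
2. **Step 2 (chromene annulation on the H-bond-chelated salicylate).** The chelated phenol may be unreactive or the yield poor. *Fallback (different mechanism):* O-alkylate 3 with 3-chloro-3-methylbut-1-yne (K2CO3, KI, CuI), then run the thermal aryl propargyl ether Claisen/1,5-H shift/6π-electrocyclisation cascade (PhNEt2, 200 °C). The sole free ortho carbon again ensures the angular regiochemistry.
3. **Step 6 (Brønsted-acid cyclodehydration with an acid-labile chromene and prenyl alkene).** Ring-opening or cyclisation of the prenyl or chromene groups could compete. *Fallback (different activation mode):* a Mitsunobu-type cyclodehydration (PPh3/DIAD, THF, 0 °C) activates the enol oxygen for intramolecular displacement by the 2-OH, so no acid is involved.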